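**Retrosynthetic overview**

- Feature: the benzene ring of the target carries Br at C4 (ortho to C3a) and at C6 (para to C3a), with C5–H and C7–H free. This is the pattern of 2,4-dibromobenzaldehyde 1: its formyl carbon becomes C3, its ipso carbon C3a, and its only free ortho C–H becomes C7a.
- C2–C3 disconnection: Knoevenagel condensation of 1 with ethyl azidoacetate 2 (through aldol adduct 3) brings in C2, N1 and a C2 ester as azidoacrylate 4.
- N1–C7a disconnection (key): thermolysis of 4, through vinyl nitrene 5, 2H-azirine 6 and 7aH-indole 7, closes the pyrrole ring, the only ring formed, onto the purchased benzene ring to give indole ester 8.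
- C2–Br disconnection: the ester of 8 is a placeholder for bromine. Saponification (salt 9, acid 10), protodecarboxylation to 4,6-dibromoindole 11, C2–H borylation to boronate 12 and bromodeboronation give target 13.

Key step: step 2

Remark: the sp3 centres of 3, 6 and 7 form without control and vanish again, and the target has no stereocentre. Azides 2 and 4 are handled in solution, and 4 is thermolysed dilute by slow addition.

**Step 1**
Reactants: 1 2,4-dibromobenzaldehyde; 2 ethyl azidoacetate
Product: 4 ethyl (Z)-2-azido-3-(2,4-dibromophenyl)acrylate, via aldol adduct 3 (not isolated)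
Conditions: 2 (4 equiv), NaOEt (4 equiv), EtOH, −10 to 0 °C; ice water
Reagents that add atoms: none
Why: Knoevenagel-type aldol condensation, in which deprotonated 2 should add to the electron-poor aldehyde to give aldol adduct 3 and E1cB loss of hydroxide should give the conjugated alkene, whose Z geometry (aryl trans to the ester, cis to the azide) is the thermodynamically preferred one.

**Step 2**
Reactants: 4 ethyl (Z)-2-azido-3-(2,4-dibromophenyl)acrylate
Product: 8 ethyl 4,6-dibromo-1H-indole-2-carboxylate, via vinyl nitrene 5 (not isolated), via 2H-azirine ester 6 (not isolated), via 7aH-indole ester 7 (not isolated)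
Conditions: xylenes (0.05 M, slow addition of 4 to the boiling solvent), 140 °C
Reagents that add atoms: none
Why: Hemetsberger–Knittel indole synthesis: at 140 °C azide 4 should lose N2 to give singlet vinyl nitrene 5, which is in equilibrium with its valence isomer, 2H-azirine 6. The pyrrole ring is closed at the N1–C7a bond by a five-atom electrocyclisation of 5 onto the ortho carbon of the arene, which gives 7aH-indole 7, and a 1,5-hydrogen shift from C7a to N1 then restores aromaticity. The closest known reaction type is the thermal cyclisation of α-azidocinnamates to indole-2-carboxylates, which is this substrate class. No stereocentre remains, because the sp3 centres of 6 and 7 are transient. The step needs site selectivity of the nitrene and the Z alkene: the second ortho position carries bromine, so a single ortho C–H is within reach, and the Z geometry holds nitrogen on the aryl side. The conditions are neutral and metal-free, so both C–Br bonds and the ester should survive.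

**Step 3**
Reactants: 8 ethyl 4,6-dibromo-1H-indole-2-carboxylate
Product: 10 4,6-dibromo-1H-indole-2-carboxylic acid, via sodium carboxylate 9 (not isolated)
Conditions: NaOH (3 equiv), EtOH/H2O, 70 °C; then 1 M HCl to pH 2
Reagents that add atoms: sodium hydroxide, [Na+].[OH-]
Why: Ester saponification (acyl substitution by hydroxide) should give carboxylate 9, which is protonated on acidification, while the aryl bromides and the indole N–H are inert to aqueous hydroxide at this temperature.

**Step 4**
Reactants: 10 4,6-dibromo-1H-indole-2-carboxylic acid
Product: 11 4,6-dibromo-1H-indole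
Conditions: Ag2CO3 (10 mol %), AcOH (5 mol %), DMSO, 120 °C
Reagents that add atoms: none
Why: Silver-catalysed protodecarboxylation of a heteroaromatic acid whose carboxyl carbon sits next to the ring heteroatom, in which decarboxylative metalation at C2 by monovalent silver is followed by protonolysis of the C–Ag bond, and monovalent silver does not insert into the C–Br bonds.

**Step 5**
Reactants: 11 4,6-dibromo-1H-indole
Product: 12 4,6-dibromo-2-(4,4,5,5-tetramethyl-1,3,2-dioxaborolan-2-yl)-1H-indole
Conditions: [Ir(OMe)(cod)]2 (1.5 mol %), 4,4′-di-tert-butyl-2,2′-bipyridine (dtbpy, 3 mol %), B2pin2 (1.0 equiv), THF, 25–50 °C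
Reagents that add atoms: bis(pinacolato)diboron, CC1(C)OB(OC1(C)C)B1OC(C)(C)C(C)(C)O1
Why: Iridium-catalysed aromatic C–H borylation (Ishiyama–Miyaura–Hartwig type), in which the tris(boryl) trivalent iridium catalyst should activate C2–H, the most acidic and least hindered C–H of an N–H indole, while C3–H is shielded by the peri C4–Br, C5–H lies between two bromines, C7–H is ortho to C6–Br, and aryl bromides do not undergo oxidative addition under these mild conditions.

**Step 6**
Reactants: 12 4,6-dibromo-2-(4,4,5,5-tetramethyl-1,3,2-dioxaborolan-2-yl)-1H-indole
Product: 13 2,4,6-tribromo-1H-indole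
Conditions: CuBr2 (3 equiv), MeOH/H2O (1:1), 80 °C
Reagents that add atoms: copper dibromide, [Cu+2].[Br-].[Br-]
Why: Copper-mediated bromodeboronation of an aryl pinacol boronate, in which transmetalation of the C2–B bond to divalent copper, oxidation by a second CuBr2 to trivalent copper and C–Br reductive elimination should place bromine at the ipso carbon C2, while C3 is guarded against electrophilic bromination by the peri C4–Br and the deactivating halogens.

**Compound list**

1 | 2,4-dibromobenzaldehyde | O=Cc1ccc(Br)cc1Br | starting material
2 | ethyl azidoacetate | CCOC(=O)CN=[N+]=[N-] | starting material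
3 | ethyl 2-azido-3-(2,4-dibromophenyl)-3-hydroxypropanoate (aldol adduct; racemic diastereomer mixture, both centres lost on dehydration) | CCOC(=O)C(N=[N+]=[N-])C(O)c1ccc(Br)cc1Br | intermediate (not isolated)
4 | ethyl (Z)-2-azido-3-(2,4-dibromophenyl)acrylate | CCOC(=O)/C(N=[N+]=[N-])=C/c1ccc(Br)cc1Br | intermediate
5 | ethyl (Z)-3-(2,4-dibromophenyl)-2-nitrenoacrylate (vinyl nitrene, monovalent nitrogen on C2) | CCOC(=O)/C([N])=C/c1ccc(Br)cc1Br | intermediate (not isolated)
6 | ethyl 2-(2,4-dibromophenyl)-2H-azirine-3-carboxylate (racemic) | CCOC(=O)C1=NC1c1ccc(Br)cc1Br | intermediate (not isolated)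
7 | ethyl 4,6-dibromo-7aH-indole-2-carboxylate (racemic) | CCOC(=O)C1=NC2C=C(Br)C=C(Br)C2=C1 | intermediate (not isolated)
8 | ethyl 4,6-dibromo-1H-indole-2-carboxylate | CCOC(=O)c1cc2c(Br)cc(Br)cc2[nH]1 | intermediate
9 | sodium 4,6-dibromo-1H-indole-2-carboxylate | [Na+].[O-]C(=O)c1cc2c(Br)cc(Br)cc2[nH]1 | intermediate (not isolated)
10 | 4,6-dibromo-1H-indole-2-carboxylic acid | OC(=O)c1cc2c(Br)cc(Br)cc2[nH]1 | intermediate
11 | 4,6-dibromo-1H-indole | Brc1cc(Br)c2cc[nH]c2c1 | intermediate
12 | 4,6-dibromo-2-(4,4,5,5-tetramethyl-1,3,2-dioxaborolan-2-yl)-1H-indole | CC1(C)OB(OC1(C)C)c1cc2c(Br)cc(Br)cc2[nH]1 | intermediate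
13 | 2,4,6-tribromo-1H-indole | Brc1cc(Br)c2cc(Br)[nH]c2c1 | target

**Step count**

Total steps: 6. Longest linear sequence: 6 steps (from 1).

**Steps most likely to fail**

1. Step 6. The C2 boronate may undergo protodeboronation in hot aqueous methanol, excess CuBr2 may brominate C3 electrophilically, or the HBr formed may hydrolyse the 2-bromoindole. Fallback from 12: oxidation of the C–B bond with NaBO3·4H2O in THF/H2O at room temperature should give the C2–OH compound, which rests as its lactam tautomer 4,6-dibromoindolin-2-one F1. Heating this with POBr3 and imidazole in 1,2-dichloroethane at 80 °C should exchange the lactam oxygen for bromine with aromatisation. The fallback returns to the route at 13.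

2. Step 5. The borylation may stall through poor solubility or diversion of the catalyst by the N–H group, or it may run on to a second borylation at C7. Fallback from 11: Boc2O with catalytic DMAP in MeCN should give tert-butyl 4,6-dibromo-1H-indole-1-carboxylate F2. Carbamate-directed C2 lithiation with LiN(iPr)2 in THF at −78 °C (an amide base, so no bromine–lithium exchange), with a short metalation time and a quench by BrCCl2CCl2Br, should give tert-butyl 2,4,6-tribromo-1H-indole-1-carboxylate F3. Methanolysis of the carbamate with K2CO3 in MeOH at room temperature then frees the N–H. The fallback replaces steps 5 and 6 and returns to the route at 13.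

3. Step 1. Ethoxide may decompose the azidoacetate with loss of N2, the reaction may stop at the aldol stage 3, or the hydroxide formed may hydrolyse the ester. Fallback from 1: Horner–Wadsworth–Emmons olefination with triethyl phosphonoacetate and NaH in THF at 0 °C should give ethyl (E)-3-(2,4-dibromophenyl)acrylate F4. Anti addition of Br2 in CH2Cl2 should give ethyl (2RS,3SR)-2,3-dibromo-3-(2,4-dibromophenyl)propanoate F5. NaN3 (3 equiv) in DMF at 25–50 °C should then effect azide substitution and elimination to the α-azidoacrylate, as is known for α,β-dibromo esters and ketones. The fallback returns to the route at 4.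

**Further compounds**

F1 | step 6 | 4,6-dibromoindolin-2-one | O=C1Cc2c(Br)cc(Br)cc2N1
F2 | step 5 | tert-butyl 4,6-dibromo-1H-indole-1-carboxylate | CC(C)(C)OC(=O)n1ccc2c(Br)cc(Br)cc21
F3 | step 5 | tert-butyl 2,4,6-tribromo-1H-indole-1-carboxylate | CC(C)(C)OC(=O)n1c(Br)cc2c(Br)cc(Br)cc21
F4 | step 1 | ethyl (E)-3-(2,4-dibromophenyl)acrylate | CCOC(=O)/C=C/c1ccc(Br)cc1Br
F5 | step 1 | ethyl (2RS,3SR)-2,3-dibromo-3-(2,4-dibromophenyl)propanoate (racemate, one enantiomer drawn) | CCOC(=O)[C@@H](Br)[C@@H](Br)c1ccc(Br)cc1Br
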